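Lactone rings A (O1, C2–C8a) and B (primed) of the target share only the C3–C3' bond. C3 (R) and C3' (S) mirror each other, and H3/H4 and H3'/H4' are cis. Formally this is a syn head-to-head dimer of two coumarins in which C4 and C4' carry hydrogen instead of being bonded. The plan therefore disconnects C3–C3' together with a sacrificial C4–C4' bond. One enantioselective irradiation of a bis(4-arylcoumarin), strapped para-oxygen to para-oxygen by O(CH2)3O and bound at lactone A to a chiral Lewis acid, makes both bonds, the cyclobutane, a cyclophane ring and four stereocentres. The overcrowded tetraaryl C4–C4' bond is later cut by electron transfer and protonated from outside.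

Key step: step 6

Assumption: coumarin locants (unit A plain, unit B primed) are kept for every strapped compound, and the (S)-configured catalyst of step 6 is taken to cover the Re face at C3 of the lactone it binds; should a pilot run show the opposite sense, its mirror image is used and nothing else changes.

Step 1
Reactants: 1 1,2,3,4-tetramethoxybenzene
Product: 4 2,3,4,5-tetramethoxyphenol, via aryllithium 2 (not isolated), via dimethyl arylboronate 3 (not isolated)
Conditions: n-BuLi, TMEDA, THF, 0 °C; B(OMe)3, −78 °C → rt; AcOH, 30% H2O2, 0 °C → rt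
Reagents that add atoms: hydrogen peroxide, OO
Why: Directed ortho-lithiation at one of the two equivalent free positions, borylation and peroxide-induced aryl migration from boron to oxygen form a standard arene-to-phenol sequence that creates no stereocentre.

Step 2
Reactants: 5 3,5-dimethoxyphenol; 6 ethyl 3-(4-hydroxyphenyl)-3-oxopropanoate
Product: 7 4-(4-hydroxyphenyl)-5,7-dimethoxy-2H-chromen-2-one
Conditions: CF3CO2H, reflux, Ar
Reagents that add atoms: none
Why: In this Pechmann condensation the strongly activated phenol attacks the protonated ketone at one of its two equivalent positions ortho to OH, transesterification and dehydration close the pyranone, and the acyl-deactivated phenol of 6 stays a spectator.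

Step 3
Reactants: 4 2,3,4,5-tetramethoxyphenol; 6 ethyl 3-(4-hydroxyphenyl)-3-oxopropanoate
Product: 8 4-(4-hydroxyphenyl)-5,6,7,8-tetramethoxy-2H-chromen-2-one
Conditions: CF3CO2H, reflux, Ar
Reagents that add atoms: none
Why: This second Pechmann condensation has only one possible regiochemistry, because 4 has a single free ring carbon, which lies ortho to OH and para to the 3-methoxy donor.

Step 4
Reactants: 7 4-(4-hydroxyphenyl)-5,7-dimethoxy-2H-chromen-2-one; 9 1,3-dibromopropane (5 equiv)
Product: 10 4-[4-(3-bromopropoxy)phenyl]-5,7-dimethoxy-2H-chromen-2-one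
Conditions: K2CO3, acetone, reflux
Reagents that add atoms: none
Why: In this Williamson ether synthesis the excess of dihalide suppresses double substitution, and the coumarin lactone tolerates carbonate in acetone.

Step 5
Reactants: 10 4-[4-(3-bromopropoxy)phenyl]-5,7-dimethoxy-2H-chromen-2-one; 8 4-(4-hydroxyphenyl)-5,6,7,8-tetramethoxy-2H-chromen-2-one
Product: 11 strapped bis(4-arylcoumarin) with units A and B joined ArO(CH2)3OAr' through the para oxygens of their C4 aryl groups
Conditions: K2CO3, DMF, 60 °C
Reagents that add atoms: none
Why: A second Williamson ether synthesis on a primary bromide joins the two different coumarins in a defined, non-statistical way.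

Step 6
Reactants: 11 strapped bis(4-arylcoumarin)
Product: 13 syn head-to-head cyclobutane photoadduct (3S,4R,3'R,4'S), via triplet 1,4-diradical 12 (not isolated)
Conditions: (S)-3,3-bis(3,5-dimethylphenyl)-1-[2-(trifluoromethyl)phenyl]tetrahydro-1H,3H-pyrrolo[1,2-c][1,3,2]oxazaborole (50 mol%), AlBr3 (50 mol%), CH2Cl2 (2 mM), −75 °C, hν (385 nm LED); Et3N quench, work-up and storage below 0 °C
Reagents that add atoms: none
Why: Proposed new method: the boron Lewis acid should sit on the carbonyl of lactone A, the better donor because its 5- and 7-OMe groups lie in plane and push through C4a–C4=C3 whereas the four buttressed OMe groups of unit B are twisted, and this complex, red-shifted and prone to intersystem crossing, should be the only species that absorbs at the chosen wavelength and reaches its triplet. C3 of the excited unit then bonds to C3' of the stacked partner, an end-to-end closure of a 17-membered ring through the strap that gives the bis(diarylmethyl) triplet 1,4-diradical 12, and after spin inversion 12 recombines at C4–C4', which closes the four-membered ring and turns the large ring into a 15-membered [5.2]paracyclophane. The nearest known reactions are the syn head-to-head photodimerisation of strapped coumarins and the oxazaborolidine–AlBr3-catalysed enantioselective intramolecular coumarin–alkene (2+2) photocycloaddition; untested is the recombination of two fully substituted diaryl carbons, which has to outrun cleavage of 12 back to 11. C3 (S in 13) is set by the catalyst, whose aryl group covers the Re face so that unit B adds to the Si face, and C4 (R) follows because a cyclobutane can only be cis-fused to the six-membered lactone. C3' (R) and C4' (S) are set by the strap, whose five atoms can bridge the two C4 aryl groups only when these stand cis on the cyclobutane, so that unit B must offer its Re face in a syn stack, again with cis fusion. The step needs head-to-head orientation and syn topology, both secured by the strap, and site selectivity of the Lewis acid for lactone A, secured only by the donor difference named above, since the same catalyst on lactone B would deliver the enantiomer.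

Step 7
Reactants: 13 syn head-to-head cyclobutane photoadduct
Product: 15 bis(trimethylsilyl acetal) of the photoadduct (3S,4R,3'R,4'S; anomers at C2 and C2'), via bis(diisobutylaluminium) hemiacetal 14 (not isolated)
Conditions: i-Bu2AlH (2.3 equiv), CH2Cl2, −78 °C; pyridine, TMSOTf, −78 → −20 °C; aq. NaHCO3, potassium sodium tartrate
Reagents that add atoms: trimethylsilyl trifluoromethanesulfonate, C[Si](C)(C)OS(=O)(=O)C(F)(F)F
Why: Reductive silylation of a lactone (aluminium hydride half-reduction of a 4-arylchroman-2-one, which stops at the chromanol level at −78 °C, with in situ O-silylation) removes both carbonyl acceptors, whose radical anions would unzip C3–C3' and revert the dimer in the next step, leaves the four ring stereocentres untouched, and gives C2/C2' anomers that vanish in step 9.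

Step 8
Reactants: 15 bis(trimethylsilyl acetal) of the photoadduct
Product: 18 strapped bis(chroman-2-ol) (3R,4S,3'S,4'R; anomers at C2 and C2'), via 4,4'-dilithio dianion 16 (not isolated), via seco bis(silyl acetal) 17 (not isolated)
Conditions: lithium naphthalenide (about 2.2 equiv, titrated to a lasting green), THF, −78 °C; AcOH, −78 °C; then AcOH/THF/H2O, rt
Reagents that add atoms: none
Why: Arene radical-anion scission of a 1,1,2,2-tetraarylethane bond, here weakened further by ring strain and two adjacent quaternary carbons, should give the kind of 1,4-bis(diarylmethyl) dianion that 1,1-diarylethenes form with lithium, and since A(1,2) strain with the in-plane C4 aryl group turns the bulky C3 substituent axial in each planar carbanion, kinetic protonation reaches C4 and C4' from the open face anti to it, which sets H4 cis to H3 (4S) and H4' cis to H3' (4'R) before aqueous acid strips the labile silyl acetals.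

Step 9
Reactants: 18 strapped bis(chroman-2-ol)
Product: 19 strapped bis-lactone hexamethyl ether (3R,4S,3'S,4'R)
Conditions: n-Pr4N[RuO4] (5 mol%), NMO, 4 Å MS, CH2Cl2, rt
Reagents that add atoms: none
Why: The Ley–Griffith oxidation of lactols to lactones is fast and essentially neutral, leaves electron-rich aryl ethers alone and should not enolise C3 or C3'.

Step 10
Reactants: 19 strapped bis-lactone hexamethyl ether
Product: 21 target CNP0064734.3 (3R,4S,3'S,4'R), via octakis(dibromoboryl) ether 20 (not isolated)
Conditions: BBr3 (20 equiv), CH2Cl2, −78 °C → rt, Ar; degassed ice-water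
Reagents that add atoms: none
Why: Boron tribromide ether cleavage, in which bromide attacks the methyl and primary strap carbons of the boron-bound ethers, frees all eight phenols in one operation, 4-arylchroman-2-ones survive it, any opened hydroxy acid recloses in the acidic quench (lactonisation onto either ortho oxygen of each ring gives the same compound), and the absence of base protects the C3 and C3' α-centres.

Compound list
1 | 1,2,3,4-tetramethoxybenzene | COc1ccc(OC)c(OC)c1OC | starting material
2 | 2,3,4,5-tetramethoxyphenyllithium | [Li]c1cc(OC)c(OC)c(OC)c1OC | intermediate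
3 | dimethyl (2,3,4,5-tetramethoxyphenyl)boronate | COB(OC)c1cc(OC)c(OC)c(OC)c1OC | intermediate
4 | 2,3,4,5-tetramethoxyphenol | COc1cc(O)c(OC)c(OC)c1OC | intermediate
5 | 3,5-dimethoxyphenol | COc1cc(O)cc(OC)c1 | starting material
6 | ethyl 3-(4-hydroxyphenyl)-3-oxopropanoate | CCOC(=O)CC(=O)c1ccc(O)cc1 | starting material
7 | 4-(4-hydroxyphenyl)-5,7-dimethoxy-2H-chromen-2-one (unit A) | COc1cc(OC)c2c(c1)OC(=O)C=C2c1ccc(O)cc1 | intermediate
8 | 4-(4-hydroxyphenyl)-5,6,7,8-tetramethoxy-2H-chromen-2-one (unit B) | COc1c(OC)c(OC)c2c(c1OC)OC(=O)C=C2c1ccc(O)cc1 | intermediate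
9 | 1,3-dibromopropane | BrCCCBr | starting material
10 | 4-[4-(3-bromopropoxy)phenyl]-5,7-dimethoxy-2H-chromen-2-one | COc1cc(OC)c2c(c1)OC(=O)C=C2c1ccc(OCCCBr)cc1 | intermediate
11 | strapped bis(4-arylcoumarin), 5,7-dimethoxy-4-{4-[3-(4-{5,6,7,8-tetramethoxy-2-oxo-2H-chromen-4-yl}phenoxy)propoxy]phenyl}-2H-chromen-2-one | COc1cc(OC)c2c(c1)OC(=O)C=C2c1ccc(OCCCOc2ccc(cc2)C2=CC(=O)Oc3c(OC)c(OC)c(OC)c(OC)c23)cc1 | intermediate
12 | triplet 1,4-diradical, C3–C3' bonded as in 13, radical centres at C4 and C4' | O=C1Oc2cc(OC)cc(OC)c2[C](c2ccc(OCCCO6)cc2)[C@@H]1[C@H]1C(=O)Oc2c(OC)c(OC)c(OC)c(OC)c2[C]1c1ccc6cc1 | intermediate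
13 | syn head-to-head photoadduct (3S,4R,3'R,4'S): both lactone rings cis-fused on one face of the cyclobutane C3–C3'–C4'–C4, with H3, H3' and the two strapped aryl groups on the other face | O=C1Oc2cc(OC)cc(OC)c2[C@@]3(c2ccc(OCCCO6)cc2)[C@@H]1[C@H]1C(=O)Oc2c(OC)c(OC)c(OC)c(OC)c2[C@@]31c1ccc6cc1 | intermediate
14 | bis(diisobutylaluminium) hemiacetal of 13 (C2 and C2' undefined) | CC(C)C[Al](CC(C)C)OC1Oc2cc(OC)cc(OC)c2[C@@]3(c2ccc(OCCCO6)cc2)[C@@H]1[C@H]1C(O[Al](CC(C)C)CC(C)C)Oc2c(OC)c(OC)c(OC)c(OC)c2[C@@]31c1ccc6cc1 | intermediate
15 | bis(trimethylsilyl acetal) of 13, 2,2'-bis(trimethylsilyloxy)chroman level (3S,4R,3'R,4'S; anomer mixture) | C[Si](C)(C)OC1Oc2cc(OC)cc(OC)c2[C@@]3(c2ccc(OCCCO6)cc2)[C@@H]1[C@H]1C(O[Si](C)(C)C)Oc2c(OC)c(OC)c(OC)c(OC)c2[C@@]31c1ccc6cc1 | intermediate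
16 | 4,4'-dilithio dianion, C4–C4' cleaved, planar carbanions at C4 and C4' | [Li+].[Li+].C[Si](C)(C)OC1Oc2cc(OC)cc(OC)c2[C-](c2ccc(OCCCO6)cc2)[C@@H]1[C@H]1C(O[Si](C)(C)C)Oc2c(OC)c(OC)c(OC)c(OC)c2[C-]1c1ccc6cc1 | intermediate
17 | seco bis(trimethylsilyl acetal) (3R,4S,3'S,4'R; anomer mixture) | C[Si](C)(C)OC1Oc2cc(OC)cc(OC)c2[C@H](c2ccc(OCCCO6)cc2)[C@@H]1[C@H]1C(O[Si](C)(C)C)Oc2c(OC)c(OC)c(OC)c(OC)c2[C@H]1c1ccc6cc1 | intermediate
18 | strapped bis(chroman-2-ol) (3R,4S,3'S,4'R; anomer mixture) | OC1Oc2cc(OC)cc(OC)c2[C@H](c2ccc(OCCCO6)cc2)[C@@H]1[C@H]1C(O)Oc2c(OC)c(OC)c(OC)c(OC)c2[C@H]1c1ccc6cc1 | intermediate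
19 | strapped bis-lactone hexamethyl ether (3R,4S,3'S,4'R), H3/H4 cis and H3'/H4' cis | O=C1Oc2cc(OC)cc(OC)c2[C@H](c2ccc(OCCCO6)cc2)[C@@H]1[C@H]1C(=O)Oc2c(OC)c(OC)c(OC)c(OC)c2[C@H]1c1ccc6cc1 | intermediate
20 | octakis(dibromoboryl) ether of the target (simplest formulation of the boron aryloxides) | O=C1Oc2cc(OB(Br)Br)cc(OB(Br)Br)c2[C@H](c2ccc(OB(Br)Br)cc2)[C@@H]1[C@H]1C(=O)Oc2c(OB(Br)Br)c(OB(Br)Br)c(OB(Br)Br)c(OB(Br)Br)c2[C@H]1c1ccc(OB(Br)Br)cc1 | intermediate
21 | CNP0064734.3, (3R,4S,3'S,4'R)-5,7,5',6',7',8'-hexahydroxy-4,4'-bis(4-hydroxyphenyl)-3,3'-bichroman-2,2'-dione | O=C1Oc2cc(O)cc(O)c2[C@H](c2ccc(O)cc2)[C@@H]1[C@H]1C(=O)Oc2c(O)c(O)c(O)c(O)c2[C@H]1c1ccc(O)cc1 | target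

Total step count: 10. Longest linear sequence: 8 steps (1 → 3 → 5 → 6 → 7 → 8 → 9 → 10; the branch 2 → 4 → 5 is equally long).

Steps most likely to fail

**Step 6.**
- The diradical may fall apart again at C3–C3' instead of closing between two crowded, fully substituted carbons.
- The adduct may reopen thermally during work-up.
- The Lewis acid may spread over lactone B and the methoxy oxygens, which erodes the enantioselectivity.
- Unbound chromophore may react in a racemic background process.

**Step 8.**
- The dianion may dissociate at C3–C3' into two monomeric radical anions before the quench.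
- Protonation may occur in part from the inner face.
- Over-titration may strip a methoxy group reductively from the pentaoxygenated ring.

The fallback changes from electron transfer in solution to surface hydrogenolysis. It sets out from 13 and comes back at 19, so steps 7 and 9 fall away, and it makes no new compound (F0).
- 13 is shaken with H2 over Pd/C in EtOAc at 0 °C to rt.
- Strained 1,2-diarylcyclobutanes are opened at the bis-benzylic bond under such conditions.
- Lactones and alkyl aryl ethers are inert, and no radical anion able to unzip the dimer arises.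
- Palladium usually replaces a benzylic σ-bond with inversion, the sense needed at C4 and C4'. Access of the surface to so hindered a bond and the steric course would both have to be established, which is why this is not the first choice.

**Step 10.**
- Cleavage of the hindered ethers and of the strap may stay incomplete.
- Long exposure to acid may enolise C3 and C3'.
- The pentaoxygenated ring may be oxidised by air during isolation.

The fallback changes from boron Lewis acid with hydrolysis to silyl-transfer dealkylation, which ends in a protected, oxygen-stable form. It sets out from 19 and comes back at 21.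
- Me3SiI (excess, CHCl3, 50 °C, Ar) should cleave all methyl ethers and both strap ethers by iodide attack at carbon. The aryl lactones have no O-alkyl bond and are not touched. The product is the octakis(trimethylsilyl) ether F1, which can be freed from reagents by evaporation and filtration.
- Degassed THF/water with citric acid then releases 21 in a nearly neutral last operation.

Further compounds
F0 | step 8 | none | none
F1 | step 10 | octakis(trimethylsilyl) ether of the target (3R,4S,3'S,4'R) | O=C1Oc2cc(O[Si](C)(C)C)cc(O[Si](C)(C)C)c2[C@H](c2ccc(O[Si](C)(C)C)cc2)[C@@H]1[C@H]1C(=O)Oc2c(O[Si](C)(C)C)c(O[Si](C)(C)C)c(O[Si](C)(C)C)c(O[Si](C)(C)C)c2[C@H]1c1ccc(O[Si](C)(C)C)cc1
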